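## Retrosynthetic overview

- The C2-symmetric tetraene is cut at both ring–diene bonds: two identical (1R,2S)-4-bromocyclohex-3-enols plus a C4 (1E,3E)-1,4-distannylbutadiene, joined last by a two-fold Stille coupling. The distannyldiene is made from two different C2 pieces by a Negishi coupling.
- The two side-chain oxiranes are installed just before the union, by reagent-controlled Shi epoxidation of the only electron-rich alkene of the bromide.
- Each cyclohexene ring is closed at the C2–C3 bond by an epoxide-initiated cation–alkyne cyclization with bromide capture. The precursor is an acyclic epoxy enyne, and the step mirrors the epoxide-triggered ring closure presumed for this isoprenoid skeleton.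
- Enabling feature: in each ring the quaternary C2 (methyl, alkyl) sits between carbinol C1 and vinylic C3–H, and C4 is the only substituted alkene carbon. The C1–OH/C2–C3 pair is the imprint of anti opening of a Z-trisubstituted oxirane at its tertiary carbon by a terminal alkyne, and C4 is the vinyl-cation carbon that takes up bromide.
- Ring order: transient 2,3-oxirane (step 1, from nerol), cyclohexene (step 5), side-chain oxirane (step 6); the halves are united in step 9.

Key step: step 5

Remark: ring numbering in each cyclohexenol is C1 (carbinol), C2 (quaternary), C3=C4 (alkene, C4 substituted), C5, C6. (1E,3E)-1,4-Bis(tributylstannyl)buta-1,3-diene is assumed not to be purchasable and is therefore made in steps 7 and 8 from commercial (E)-1,2-bis(tributylstannyl)ethene.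

## Route

Step 1
Reactants: 1 nerol [(2Z)-3,7-dimethylocta-2,6-dien-1-ol]
Product: 2 [(2R,3S)-3-methyl-3-(4-methylpent-3-en-1-yl)oxiran-2-yl]methanol
Conditions: Ti(OiPr)4 (10 mol %), D-(−)-diethyl tartrate (12 mol %), t-BuOOH (2 equiv, decane), 4 Å molecular sieves, CH2Cl2, −20 °C
Reagents that add atoms: tert-butyl hydroperoxide, CC(C)(C)OO
Why: Sharpless asymmetric epoxidation touches only the allylic 2,3-alkene (the remote 6,7-alkene has no directing hydroxyl), and D-(−)-tartrate should deliver oxygen to the face that gives the (2R,3S)-oxirane, the Z geometry of nerol fixing CH2OH and the homoprenyl chain cis.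

Step 2
Reactants: 2 [(2R,3S)-3-methyl-3-(4-methylpent-3-en-1-yl)oxiran-2-yl]methanol
Product: 3 [(2R,3S)-3-methyl-3-(4-methylpent-3-en-1-yl)oxiran-2-yl]methyl trifluoromethanesulfonate
Conditions: Tf2O (1.1 equiv), 2,6-lutidine (1.3 equiv), CH2Cl2, −78 °C; cold aqueous work-up, used crude
Reagents that add atoms: trifluoromethanesulfonic anhydride, O=S(=O)(OS(=O)(=O)C(F)(F)F)C(F)(F)F
Why: O-sulfonylation of a primary alcohol with a hindered base at low temperature should leave the oxirane and both stereocenters untouched.

Step 3
Reactants: 3 [(2R,3S)-3-methyl-3-(4-methylpent-3-en-1-yl)oxiran-2-yl]methyl trifluoromethanesulfonate; 4 1-(trimethylsilyl)propyne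
Product: 5 trimethyl{4-[(2R,3S)-3-methyl-3-(4-methylpent-3-en-1-yl)oxiran-2-yl]but-1-yn-1-yl}silane
Conditions: 4 (1.3 equiv), n-BuLi (1.2 equiv), THF, −78 → −20 °C; then 3, THF, −78 °C
Reagents that add atoms: 1-(trimethylsilyl)propyne, CC#C[Si](C)(C)C
Why: SN2 alkylation of the lithiated silylpropyne by the primary triflate should be much faster at −78 °C than attack on the trisubstituted oxirane, the silyl group steering reaction to the propargylic rather than the allenic terminus, with no stereocenter involved.

Step 4
Reactants: 5 trimethyl{4-[(2R,3S)-3-methyl-3-(4-methylpent-3-en-1-yl)oxiran-2-yl]but-1-yn-1-yl}silane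
Product: 6 (2R,3S)-2-(but-3-yn-1-yl)-3-methyl-3-(4-methylpent-3-en-1-yl)oxirane
Conditions: K2CO3 (0.2 equiv), MeOH, 20 °C
Reagents that add atoms: none
Why: Base-catalysed methanolysis of the C(sp)–Si bond (protodesilylation) should free the terminal alkyne without affecting the oxirane or the alkene.

Step 5
Reactants: 6 (2R,3S)-2-(but-3-yn-1-yl)-3-methyl-3-(4-methylpent-3-en-1-yl)oxirane
Product: 7 (1R,2S)-4-bromo-2-methyl-2-(4-methylpent-3-en-1-yl)cyclohex-3-en-1-ol
Conditions: SnBr4 (1.1 equiv), 2,6-di-tert-butyl-4-methylpyridine (0.2 equiv), CH2Cl2, −78 °C; then aq. NaHCO3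
Reagents that add atoms: tin tetrabromide, Br[Sn](Br)(Br)Br
Why: SnBr4 coordinates the oxirane oxygen and the C–O bond at the fully substituted carbon lengthens while the terminal alkyne carbon (the Markovnikov terminus) attacks that carbon from the face opposite the departing oxygen; the cyclohex-1-enyl cation formed at the former internal alkyne carbon is captured by bromide from the bromostannate. The closest known reaction type is the epoxide-initiated cation–π (polyene-type) cyclization with an alkyne terminator and halide capture, the carbocyclic counterpart of the alkynyl Prins reaction. The single new ring closes 6-endo-dig at the alkyne and by endo-type opening of the oxirane at its distal, tertiary carbon, so both oxirane carbons end up in the ring. C1 keeps its C–O bond and hence its (R) configuration, whereas quaternary C2 is created with inversion, so the Z geometry and absolute configuration of 6 are translated into the (1R,2S) array with hydroxyl and homoprenyl chain cis. The step needs C–C bond formation to outrun bromide opening and 1,2-hydride shift, which the six-membered chair-like delivery of the alkyne and the low temperature should favour, and it needs a single alkene regioisomer, which is guaranteed because the ring double bond is the former triple bond and no proton is lost. The 4-methylpent-3-enyl alkene should not compete, since it could only close a four-membered ring or an anti-Markovnikov five-membered ring.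

Step 6
Reactants: 7 (1R,2S)-4-bromo-2-methyl-2-(4-methylpent-3-en-1-yl)cyclohex-3-en-1-ol
Product: 8 (1R,2S)-4-bromo-2-{2-[(2R)-3,3-dimethyloxiran-2-yl]ethyl}-2-methylcyclohex-3-en-1-ol
Conditions: D-fructose-derived ketone catalyst (1,2:4,5-di-O-isopropylidene-β-D-erythro-2,3-hexodiulo-2,6-pyranose, 0.3 equiv), KHSO5 (as 2KHSO5·KHSO4·K2SO4), K2CO3, Bu4NHSO4 (cat.), MeCN/dimethoxymethane–aq. Na2B4O7 buffer (pH ≈ 10.5), 0 °C
Reagents that add atoms: potassium peroxymonosulfate, [K+].[O-]S(=O)(=O)OO
Why: In this Shi epoxidation the chiral dioxirane should oxidize the electron-rich trisubstituted side-chain alkene far faster than the electron-poor bromoalkene or the alcohol, and its spiro transition state should set the new (R) center under reagent control, independent of the remote ring stereocenters.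

Step 7
Reactants: 9 (E)-1,2-bis(tributylstannyl)ethene
Product: 10 (E)-tributyl(2-iodoethenyl)stannane
Conditions: I2 (1.0 equiv, slow addition), Et2O, −20 → 0 °C, dark
Reagents that add atoms: iodine, II
Why: Electrophilic ipso-iododestannylation of an alkenylstannane proceeds with retention of alkene geometry, and the iodoalkene formed is much less nucleophilic at its remaining C–Sn bond, so one equivalent of iodine should stop at the mono-iodide.

Step 8
Reactants: 9 (E)-1,2-bis(tributylstannyl)ethene; 10 (E)-tributyl(2-iodoethenyl)stannane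
Product: 13 (1E,3E)-1,4-bis(tributylstannyl)buta-1,3-diene, via (E)-2-(tributylstannyl)vinyllithium 11 (not isolated), via (E)-2-(tributylstannyl)vinylzinc chloride 12 (not isolated)
Conditions: 9 (1.1 equiv), n-BuLi (1.1 equiv), THF, −78 °C; ZnCl2 (1.1 equiv, THF), −78 → 0 °C; then 10 (1.0 equiv), Pd(PPh3)4 (5 mol %), THF, 0 → 20 °C, dark
Reagents that add atoms: (E)-tributyl(2-iodoethenyl)stannane, CCCC[Sn](CCCC)(CCCC)/C=C/I
Why: Tin–lithium exchange of one stannyl group of 9, transmetalation to zinc and Negishi coupling with the alkenyl iodide all proceed with retention of the E geometry, and at or below 20 °C zinc-to-palladium transmetalation should be far faster than Stille coupling of any C–Sn bond, so both stannyl groups are carried into the E,E-diene.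

Step 9
Reactants: 8 (1R,2S)-4-bromo-2-{2-[(2R)-3,3-dimethyloxiran-2-yl]ethyl}-2-methylcyclohex-3-en-1-ol (2 equiv); 13 (1E,3E)-1,4-bis(tributylstannyl)buta-1,3-diene (1 equiv)
Product: 14 (1R,1'R,2S,2'S)-4,4'-[(1E,3E)-buta-1,3-diene-1,4-diyl]bis(2-{2-[(2R)-3,3-dimethyloxiran-2-yl]ethyl}-2-methylcyclohex-3-en-1-ol)
Conditions: Pd(P(t-Bu)3)2 (10 mol %), CsF (4.4 equiv), 1,4-dioxane, 45 °C, degassed, dark
Reagents that add atoms: (1E,3E)-1,4-bis(tributylstannyl)buta-1,3-diene, CCCC[Sn](CCCC)(CCCC)/C=C/C=C/[Sn](CCCC)(CCCC)CCCC
Why: In this two-fold Stille coupling, oxidative addition of each alkenyl bromide to zerovalent palladium, fluoride-assisted transmetalation and reductive elimination all occur with retention, so the E,E geometry of 13 and the ring-alkene position are carried into the tetraene while the free hydroxyls and non-allylic oxiranes tolerate the neutral conditions.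

## Compound list

1 | nerol, (2Z)-3,7-dimethylocta-2,6-dien-1-ol | CC(C)=CCC/C(C)=C\CO | starting material
2 | [(2R,3S)-3-methyl-3-(4-methylpent-3-en-1-yl)oxiran-2-yl]methanol | OC[C@H]1O[C@@]1(C)CCC=C(C)C | intermediate
3 | [(2R,3S)-3-methyl-3-(4-methylpent-3-en-1-yl)oxiran-2-yl]methyl trifluoromethanesulfonate | FC(F)(F)S(=O)(=O)OC[C@H]1O[C@@]1(C)CCC=C(C)C | intermediate
4 | 1-(trimethylsilyl)propyne | CC#C[Si](C)(C)C | starting material
5 | trimethyl{4-[(2R,3S)-3-methyl-3-(4-methylpent-3-en-1-yl)oxiran-2-yl]but-1-yn-1-yl}silane | C[Si](C)(C)C#CCC[C@H]1O[C@@]1(C)CCC=C(C)C | intermediate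
6 | (2R,3S)-2-(but-3-yn-1-yl)-3-methyl-3-(4-methylpent-3-en-1-yl)oxirane | C#CCC[C@H]1O[C@@]1(C)CCC=C(C)C | intermediate
7 | (1R,2S)-4-bromo-2-methyl-2-(4-methylpent-3-en-1-yl)cyclohex-3-en-1-ol | CC(C)=CCC[C@@]1(C)C=C(Br)CC[C@H]1O | intermediate
8 | (1R,2S)-4-bromo-2-{2-[(2R)-3,3-dimethyloxiran-2-yl]ethyl}-2-methylcyclohex-3-en-1-ol | CC1(C)O[C@@H]1CC[C@@]1(C)C=C(Br)CC[C@H]1O | intermediate
9 | (E)-1,2-bis(tributylstannyl)ethene | CCCC[Sn](CCCC)(CCCC)/C=C/[Sn](CCCC)(CCCC)CCCC | starting material
10 | (E)-tributyl(2-iodoethenyl)stannane | CCCC[Sn](CCCC)(CCCC)/C=C/I | intermediate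
11 | (E)-2-(tributylstannyl)vinyllithium | [Li]/C=C/[Sn](CCCC)(CCCC)CCCC | intermediate
12 | (E)-2-(tributylstannyl)vinylzinc chloride | Cl[Zn]/C=C/[Sn](CCCC)(CCCC)CCCC | intermediate
13 | (1E,3E)-1,4-bis(tributylstannyl)buta-1,3-diene | CCCC[Sn](CCCC)(CCCC)/C=C/C=C/[Sn](CCCC)(CCCC)CCCC | intermediate
14 | (1R,1'R,2S,2'S)-4,4'-[(1E,3E)-buta-1,3-diene-1,4-diyl]bis(2-{2-[(2R)-3,3-dimethyloxiran-2-yl]ethyl}-2-methylcyclohex-3-en-1-ol) | CC1(C)O[C@@H]1CC[C@@]1(C)C=C(/C=C/C=C/C2=C[C@](C)(CC[C@H]3OC3(C)C)[C@H](O)CC2)CC[C@H]1O | target

## Step count and risks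

Total step count: 9. Longest linear sequence: 7 (steps 1–6 and 9); steps 7 and 8 form a two-step branch.

Steps most likely to fail:

1. Step 5. Capture of the tertiary carbocation by bromide (bromohydrin formation) or a 1,2-hydride shift to the ketone may outrun ring closure by the weakly nucleophilic terminal alkyne, and partial ionization to a free cation would erode the stereospecific transfer to the quaternary center. The fallback sets out from 5 (step 4 is omitted) and uses a silicon-directed terminator. Under the same type of Lewis acid the more nucleophilic silicon-bearing alkyne carbon should attack (ipso) to give a cyclohexenyl cation stabilized by the β-silyl group, and bromide capture should give (1R,2R)-4-bromo-2-methyl-2-(4-methylpent-3-en-1-yl)-3-(trimethylsilyl)cyclohex-3-en-1-ol F1. Hydroxyl-assisted protodesilylation (alkoxide-triggered 1,4 carbon-to-oxygen silyl shift of the Brook type, cat. KOt-Bu in wet DMSO) should then remove silicon, and the route is rejoined at 7.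

2. Step 9. The second coupling may stall at the mono-coupled stage, the distannane may protodestannylate or homocouple, and the tetraene may isomerize or decompose on prolonged warming; the supply of 13 through the branch is a further uncertainty. The fallback sets out from 8 and builds the diene stepwise from commercial 9, so steps 7 and 8 are not needed. Mono-Stille coupling of 8 with excess 9 (Pd(PPh3)4, toluene, 80 °C) should give (1R,2S)-2-{2-[(2R)-3,3-dimethyloxiran-2-yl]ethyl}-2-methyl-4-[(E)-2-(tributylstannyl)ethenyl]cyclohex-3-en-1-ol F2. Iododestannylation of half of this material (I2, CH2Cl2, 0 °C) should give (1R,2S)-2-{2-[(2R)-3,3-dimethyloxiran-2-yl]ethyl}-4-[(E)-2-iodoethenyl]-2-methylcyclohex-3-en-1-ol F3. Cross-coupling of the two halves (Pd2(dba)3, AsPh3, NMP, 20 °C) should form the central bond, and the route is rejoined at 14.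

3. Step 3. Attack of the organolithium on the oxirane, base-induced decomposition of the epoxy triflate, or allenyl-type attack may compete with the wanted propargylic substitution. The fallback sets out from 3 and homologates in stages with a small stabilized nucleophile. LiCH2CN (from CH3CN and n-BuLi, THF, −78 °C) should give 3-[(2R,3S)-3-methyl-3-(4-methylpent-3-en-1-yl)oxiran-2-yl]propanenitrile F4. Reduction with i-Bu2AlH (CH2Cl2, −78 °C, aqueous work-up) should give 3-[(2R,3S)-3-methyl-3-(4-methylpent-3-en-1-yl)oxiran-2-yl]propanal F5. Seyferth–Gilbert homologation (dimethyl (1-diazo-2-oxopropyl)phosphonate, K2CO3, MeOH) should give the terminal alkyne directly, and the route is rejoined at 6.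

Further compounds
F1 | step 5 | (1R,2R)-4-bromo-2-methyl-2-(4-methylpent-3-en-1-yl)-3-(trimethylsilyl)cyclohex-3-en-1-ol | CC(C)=CCC[C@@]1(C)C([Si](C)(C)C)=C(Br)CC[C@H]1O
F2 | step 9 | (1R,2S)-2-{2-[(2R)-3,3-dimethyloxiran-2-yl]ethyl}-2-methyl-4-[(E)-2-(tributylstannyl)ethenyl]cyclohex-3-en-1-ol | CC1(C)O[C@@H]1CC[C@@]1(C)C=C(/C=C/[Sn](CCCC)(CCCC)CCCC)CC[C@H]1O
F3 | step 9 | (1R,2S)-2-{2-[(2R)-3,3-dimethyloxiran-2-yl]ethyl}-4-[(E)-2-iodoethenyl]-2-methylcyclohex-3-en-1-ol | CC1(C)O[C@@H]1CC[C@@]1(C)C=C(/C=C/I)CC[C@H]1O
F4 | step 3 | 3-[(2R,3S)-3-methyl-3-(4-methylpent-3-en-1-yl)oxiran-2-yl]propanenitrile | N#CCC[C@H]1O[C@@]1(C)CCC=C(C)C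
F5 | step 3 | 3-[(2R,3S)-3-methyl-3-(4-methylpent-3-en-1-yl)oxiran-2-yl]propanal | O=CCC[C@H]1O[C@@]1(C)CCC=C(C)C
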